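**Plan**

- Retrosynthesis: the 2'-O-silyl group is removed first. Both aryl–C(quaternary) bonds (at C6 and C5') are then cut together by a retro-Claisen step to a 7,4'-bis(prenyl) ether. The O1–C8a aryl ether bond of the pyran ring follows, and last the C3–C4 bond, which leaves a ring-B arylacetyl imide and a ring-A benzylic bromide.
- Forward: ring B (steps 1–3) and ring A (steps 4–6) are built separately and joined at C3–C4 (step 7). The auxiliary is reduced off (step 8). The pyran ring, the only ring formed, closes by O1–C8a coupling (step 9). Both prenyl groups then move from oxygen to carbon (step 10), and fluoride frees 2'-OH (step 11).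
- Enabling feature: the 1,1-dimethylallyl groups on C6 (ring A) and C5' (ring B) each stand ortho to a free phenol (7-OH, 4'-OH) and para to a second oxygen (O1, 2'-O). This is the pattern an aromatic Claisen rearrangement of O-prenyl ethers leaves behind.
- Stereochemistry: the single stereocentre C3 (R) is set in step 7 by alkylation of a sodium (Z)-enolate under control of an oxazolidinone auxiliary of R configuration, and is carried unchanged to the end.

Key step: step 10

Assumption: isoflavan numbering is used (O1, C2–C4, C4a–C8a; primed locants for ring B), and "prenyl" stands for 3-methylbut-2-enyl.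

**Route**

Step 1
Reactants: 1 2,4-dihydroxyphenylacetic acid; 2 prenyl bromide (1-bromo-3-methylbut-2-ene)
Product: 4 2-[2-hydroxy-4-(3-methylbut-2-enyloxy)phenyl]acetic acid, via disodium salt 3 (not isolated)
Conditions: NaH (2.05 equiv), DMF, 0 °C; then 2 (1.0 equiv), 0 °C to rt; cold 1 M HCl to pH 3
Reagents that add atoms: none
Why: Williamson ether synthesis on the dianion should be selective because, with two equivalents of base, only one phenol is ionised beside the carboxylate and this should be the unhindered 4-OH (the 2-OH is tied up in a hydrogen bond to the neighbouring carboxylate), while a phenoxide is far more nucleophilic than a carboxylate towards an allylic bromide in DMF.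

Step 2
Reactants: 4 2-[2-hydroxy-4-(3-methylbut-2-enyloxy)phenyl]acetic acid
Product: 6 2-[4-(3-methylbut-2-enyloxy)-2-(triisopropylsilyloxy)phenyl]acetic acid, via silyl ester 5 (not isolated)
Conditions: TIPSCl (2.3 equiv), imidazole, DMF, rt; then K2CO3, THF/MeOH/H2O, 0 °C; cold 1 M HCl to pH 4
Reagents that add atoms: triisopropylsilyl chloride CC(C)[Si](Cl)(C(C)C)C(C)C
Why: Silylation of phenols and acids with a trialkylsilyl chloride and imidazole is general, and the selective hydrolysis rests on the far greater lability of a silyl ester towards aqueous carbonate compared with a hindered aryl triisopropylsilyl ether.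

Step 3
Reactants: 6 2-[4-(3-methylbut-2-enyloxy)-2-(triisopropylsilyloxy)phenyl]acetic acid; 7 (R)-4-benzyl-2-oxazolidinone
Product: 9 (4R)-4-benzyl-3-{2-[4-(3-methylbut-2-enyloxy)-2-(triisopropylsilyloxy)phenyl]acetyl}oxazolidin-2-one, via mixed pivalic anhydride 8 (not isolated)
Conditions: PivCl, Et3N, THF, −20 °C; then 7, LiCl, −20 °C to rt
Reagents that add atoms: none
Why: N-Acylation of an oxazolidinone through a mixed pivalic anhydride with LiCl and Et3N is a standard mild route to Evans imides, the tert-butyl group steering the nitrogen nucleophile to the arylacetyl carbonyl and the weak base sparing the acidic benzylic position.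

Step 4
Reactants: 10 2-bromo-4-hydroxybenzaldehyde; 2 prenyl bromide
Product: 11 2-bromo-4-(3-methylbut-2-enyloxy)benzaldehyde
Conditions: K2CO3, acetone, reflux
Reagents that add atoms: none
Why: Williamson ether synthesis of an acidic, unhindered para-formyl phenoxide with a reactive allylic bromide under carbonate conditions that leave the aldehyde and the aryl bromide alone.

Step 5
Reactants: 11 2-bromo-4-(3-methylbut-2-enyloxy)benzaldehyde
Product: 12 [2-bromo-4-(3-methylbut-2-enyloxy)phenyl]methanol
Conditions: NaBH4, MeOH/THF, 0 °C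
Reagents that add atoms: none
Why: Chemoselective borohydride reduction of an aromatic aldehyde, to which the aryl bromide, the allyl ether and the trisubstituted alkene are inert.

Step 6
Reactants: 12 [2-bromo-4-(3-methylbut-2-enyloxy)phenyl]methanol
Product: 13 2-bromo-1-(bromomethyl)-4-(3-methylbut-2-enyloxy)benzene
Conditions: CBr4, PPh3, CH2Cl2, 0 °C; used promptly
Reagents that add atoms: carbon tetrabromide BrC(Br)(Br)Br
Why: The Appel reaction turns the benzylic alcohol into the bromide under neutral conditions, which avoids the hydrogen bromide that would attack the acid-sensitive prenyl ether.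

Step 7
Reactants: 9 (4R)-4-benzyl-3-{2-[4-(3-methylbut-2-enyloxy)-2-(triisopropylsilyloxy)phenyl]acetyl}oxazolidin-2-one; 13 2-bromo-1-(bromomethyl)-4-(3-methylbut-2-enyloxy)benzene
Product: 15 (4R)-4-benzyl-3-{(2R)-3-[2-bromo-4-(3-methylbut-2-enyloxy)phenyl]-2-[4-(3-methylbut-2-enyloxy)-2-(triisopropylsilyloxy)phenyl]propanoyl}oxazolidin-2-one, via sodium (Z)-enolate 14 (not isolated)
Conditions: NaN(SiMe3)2, THF, −78 °C; then 13, −78 to −40 °C
Reagents that add atoms: none
Why: Evans asymmetric alkylation: NaN(SiMe3)2 should give the sodium-chelated (Z)-enolate 14, whose face on the side of the 4-benzyl group is shielded, so that the reactive benzylic bromide adds to the open face and sets the new stereocentre (later C3) as R.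

Step 8
Reactants: 15 (4R)-4-benzyl-3-{(2R)-3-[2-bromo-4-(3-methylbut-2-enyloxy)phenyl]-2-[4-(3-methylbut-2-enyloxy)-2-(triisopropylsilyloxy)phenyl]propanoyl}oxazolidin-2-one
Product: 16 (2R)-3-[2-bromo-4-(3-methylbut-2-enyloxy)phenyl]-2-[4-(3-methylbut-2-enyloxy)-2-(triisopropylsilyloxy)phenyl]propan-1-ol
Conditions: LiBH4, MeOH (1 equiv), THF, 0 °C
Reagents that add atoms: none
Why: Reductive cleavage of the N-acyloxazolidinone with LiBH4 and one equivalent of methanol should give the primary alcohol and the intact auxiliary, the exocyclic carbonyl being the more electrophilic one, and it leaves the aryl bromide, the silyl ether and the alpha-aryl stereocentre untouched.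

Step 9
Reactants: 16 (2R)-3-[2-bromo-4-(3-methylbut-2-enyloxy)phenyl]-2-[4-(3-methylbut-2-enyloxy)-2-(triisopropylsilyloxy)phenyl]propan-1-ol
Product: 17 (3R)-7-(3-methylbut-2-enyloxy)-3-[4-(3-methylbut-2-enyloxy)-2-(triisopropylsilyloxy)phenyl]chroman
Conditions: Pd(OAc)2 (5 mol %), racemic 2-(di-tert-butylphosphino)-1,1'-binaphthyl (6 mol %), Cs2CO3, toluene, 65 °C
Reagents that add atoms: none
Why: Intramolecular palladium-catalysed aryl ether formation of the Buchwald–Hartwig type should close the six-membered pyran ring at O1–C8a, the bulky electron-rich biarylphosphine speeding C–O reductive elimination ahead of beta-hydride elimination of the primary alkoxide, without involving the stereocentre.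

Step 10
Reactants: 17 (3R)-7-(3-methylbut-2-enyloxy)-3-[4-(3-methylbut-2-enyloxy)-2-(triisopropylsilyloxy)phenyl]chroman
Product: 20 (3R)-3-[4-hydroxy-5-(2-methylbut-3-en-2-yl)-2-(triisopropylsilyloxy)phenyl]-6-(2-methylbut-3-en-2-yl)chroman-7-ol (2'-O-triisopropylsilyl manuifolin E), via ring-A-rearranged monophenol 18 (not isolated), via ring-B-rearranged monophenol 19 (not isolated)
Conditions: N,N-diethylaniline (degassed), 190 °C, sealed tube, argon, short heating followed by TLC
Reagents that add atoms: none
Why: Each aryl prenyl ether should undergo a concerted suprafacial [3,3]-sigmatropic shift through a chair-like six-membered transition state, in which the O–CH2 bond breaks while the dimethyl-bearing allyl terminus bonds to the ortho carbon with allylic inversion, giving an ortho-dienone that tautomerises to the phenol; the two events are independent and run in the same heating period by way of the monophenols 18 and 19. The closest known reaction type is the thermal aromatic Claisen rearrangement of prenyl ethers of 3-alkoxyphenols to 2-(1,1-dimethylallyl)-5-alkoxyphenols in a basic aniline solvent. No ring is closed and no stereocentre is created, since each new quaternary carbon carries two methyl groups and C3 is a remote spectator that the pericyclic process does not touch. The selectivity needed is C6 over C8 and C5' over C3': C8 and C3' each lie between two oxygen substituents, so the incoming tertiary carbon would be flanked on both sides (at C3' by the bulky silyl ether), whereas C6 and C5' have only a hydrogen neighbour and are para to the donor oxygens O1 and 2'-O. Because the para positions C4a and C1' are substituted, a further shift to a para position cannot aromatise, and the amine solvent, the absence of acid and the short heating time should hold back abnormal Claisen rearrangement and cyclisation of the ortho-(1,1-dimethylallyl)phenols to dihydrobenzofurans.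

Step 11
Reactants: 20 2'-O-triisopropylsilyl manuifolin E
Product: 21 manuifolin E, (3R)-3-[2,4-dihydroxy-5-(2-methylbut-3-en-2-yl)phenyl]-6-(2-methylbut-3-en-2-yl)chroman-7-ol
Conditions: Bu4NF, AcOH (1:1), THF, 0 °C, argon
Reagents that add atoms: none
Why: Fluoride-induced cleavage of the aryl silyl ether is driven by the strong Si–F bond, and buffering with acetic acid keeps the electron-rich phenols protonated and the 1,1-dimethylallyl groups and C3 untouched.

**Compound list**

1 | 2,4-dihydroxyphenylacetic acid | OC(=O)Cc1ccc(O)cc1O | starting material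
2 | prenyl bromide (1-bromo-3-methylbut-2-ene) | CC(C)=CCBr | starting material
3 | disodium 2-(2-hydroxy-4-oxidophenyl)acetate | [Na+].[Na+].[O-]C(=O)Cc1ccc([O-])cc1O | intermediate
4 | 2-[2-hydroxy-4-(3-methylbut-2-enyloxy)phenyl]acetic acid | OC(=O)Cc1ccc(OCC=C(C)C)cc1O | intermediate
5 | triisopropylsilyl 2-[4-(3-methylbut-2-enyloxy)-2-(triisopropylsilyloxy)phenyl]acetate | CC(C)[Si](OC(=O)Cc1ccc(OCC=C(C)C)cc1O[Si](C(C)C)(C(C)C)C(C)C)(C(C)C)C(C)C | intermediate
6 | 2-[4-(3-methylbut-2-enyloxy)-2-(triisopropylsilyloxy)phenyl]acetic acid | OC(=O)Cc1ccc(OCC=C(C)C)cc1O[Si](C(C)C)(C(C)C)C(C)C | intermediate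
7 | (R)-4-benzyl-2-oxazolidinone | O=C1N[C@H](Cc2ccccc2)CO1 | starting material
8 | 2-[4-(3-methylbut-2-enyloxy)-2-(triisopropylsilyloxy)phenyl]acetic pivalic anhydride | CC(C)(C)C(=O)OC(=O)Cc1ccc(OCC=C(C)C)cc1O[Si](C(C)C)(C(C)C)C(C)C | intermediate
9 | (4R)-4-benzyl-3-{2-[4-(3-methylbut-2-enyloxy)-2-(triisopropylsilyloxy)phenyl]acetyl}oxazolidin-2-one | O=C(Cc1ccc(OCC=C(C)C)cc1O[Si](C(C)C)(C(C)C)C(C)C)N1C(=O)OC[C@H]1Cc1ccccc1 | intermediate
10 | 2-bromo-4-hydroxybenzaldehyde | O=Cc1ccc(O)cc1Br | starting material
11 | 2-bromo-4-(3-methylbut-2-enyloxy)benzaldehyde | O=Cc1ccc(OCC=C(C)C)cc1Br | intermediate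
12 | [2-bromo-4-(3-methylbut-2-enyloxy)phenyl]methanol | OCc1ccc(OCC=C(C)C)cc1Br | intermediate
13 | 2-bromo-1-(bromomethyl)-4-(3-methylbut-2-enyloxy)benzene | BrCc1ccc(OCC=C(C)C)cc1Br | intermediate
14 | sodium (Z)-enolate of imide 9 | [Na+].[O-]/C(=C\c1ccc(OCC=C(C)C)cc1O[Si](C(C)C)(C(C)C)C(C)C)N1C(=O)OC[C@H]1Cc1ccccc1 | intermediate
15 | (4R)-4-benzyl-3-{(2R)-3-[2-bromo-4-(3-methylbut-2-enyloxy)phenyl]-2-[4-(3-methylbut-2-enyloxy)-2-(triisopropylsilyloxy)phenyl]propanoyl}oxazolidin-2-one | O=C([C@@H](c1ccc(OCC=C(C)C)cc1O[Si](C(C)C)(C(C)C)C(C)C)Cc1ccc(OCC=C(C)C)cc1Br)N1C(=O)OC[C@H]1Cc1ccccc1 | intermediate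
16 | (2R)-3-[2-bromo-4-(3-methylbut-2-enyloxy)phenyl]-2-[4-(3-methylbut-2-enyloxy)-2-(triisopropylsilyloxy)phenyl]propan-1-ol | OC[C@@H](c1ccc(OCC=C(C)C)cc1O[Si](C(C)C)(C(C)C)C(C)C)Cc1ccc(OCC=C(C)C)cc1Br | intermediate
17 | (3R)-7-(3-methylbut-2-enyloxy)-3-[4-(3-methylbut-2-enyloxy)-2-(triisopropylsilyloxy)phenyl]chroman | CC(C)=CCOc1ccc2c(c1)OC[C@@H](c1ccc(OCC=C(C)C)cc1O[Si](C(C)C)(C(C)C)C(C)C)C2 | intermediate
18 | (3R)-6-(2-methylbut-3-en-2-yl)-3-[4-(3-methylbut-2-enyloxy)-2-(triisopropylsilyloxy)phenyl]chroman-7-ol | C=CC(C)(C)c1cc2c(cc1O)OC[C@@H](c1ccc(OCC=C(C)C)cc1O[Si](C(C)C)(C(C)C)C(C)C)C2 | intermediate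
19 | (3R)-3-[4-hydroxy-5-(2-methylbut-3-en-2-yl)-2-(triisopropylsilyloxy)phenyl]-7-(3-methylbut-2-enyloxy)chroman | CC(C)=CCOc1ccc2c(c1)OC[C@@H](c1cc(C(C)(C)C=C)c(O)cc1O[Si](C(C)C)(C(C)C)C(C)C)C2 | intermediate
20 | (3R)-3-[4-hydroxy-5-(2-methylbut-3-en-2-yl)-2-(triisopropylsilyloxy)phenyl]-6-(2-methylbut-3-en-2-yl)chroman-7-ol (2'-O-triisopropylsilyl manuifolin E) | C=CC(C)(C)c1cc2c(cc1O)OC[C@@H](c1cc(C(C)(C)C=C)c(O)cc1O[Si](C(C)C)(C(C)C)C(C)C)C2 | intermediate
21 | manuifolin E, (3R)-3-[2,4-dihydroxy-5-(2-methylbut-3-en-2-yl)phenyl]-6-(2-methylbut-3-en-2-yl)chroman-7-ol | C=CC(C)(C)c1cc2c(cc1O)OC[C@@H](c1cc(C(C)(C)C=C)c(O)cc1O)C2 | target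

**Count**

Total steps: 11. Longest linear sequence: 8 steps (steps 1–3 and 7–11; the ring-A branch, steps 4–6 and 7–11, is equally long).

**Steps most likely to fail**

1. Step 10. The process at risk is onward reaction of the first-formed ortho-(1,1-dimethylallyl)phenols (abnormal Claisen rearrangement, ring closure of the phenol onto the vinyl group) while the slower of the two rearrangements is still running. Migration of the ring-A prenyl group to C8 is a second risk, because the ring oxygen blocks C8 less than the silyl ether blocks C3'. The fallback sets out from 17 and comes back at 20. It replaces direct isolation of the free phenols by a capture-then-release sequence: 17 would be heated in N,N-diethylaniline with acetic anhydride and NaOAc, so that each phenol is acetylated as soon as it forms. This should give (3R)-3-[4-acetoxy-5-(2-methylbut-3-en-2-yl)-2-(triisopropylsilyloxy)phenyl]-6-(2-methylbut-3-en-2-yl)chroman-7-yl acetate F1. Methanolysis of the two aryl acetates with K2CO3 in methanol at 0 °C should then give 20.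

2. Step 1. The process at risk is loss of regiocontrol by alkylation of the 2-phenoxide or the carboxylate, together with double alkylation. The fallback sets out from prenyl bromide 2 and comes back at acid 6, with the regiochemistry fixed by a hydrogen-bonded salicylaldehyde. Purchased 2,4-dihydroxybenzaldehyde, whose 2-OH is locked to the formyl group, would be alkylated with 2 (K2CO3, acetone) at the 4-OH only, to give 2-hydroxy-4-(3-methylbut-2-enyloxy)benzaldehyde F2. Silylation (TIPSCl, imidazole, DMF) should give 4-(3-methylbut-2-enyloxy)-2-(triisopropylsilyloxy)benzaldehyde F3. Wittig methylenation (Ph3P=CH2, THF) should give 1-ethenyl-4-(3-methylbut-2-enyloxy)-2-(triisopropylsilyloxy)benzene F4. Hydroboration with 9-borabicyclo[3.3.1]nonane, which should take the vinyl group and leave the trisubstituted prenyl alkene, followed by oxidation with NaBO3·4H2O, should give 2-[4-(3-methylbut-2-enyloxy)-2-(triisopropylsilyloxy)phenyl]ethanol F5. Oxidation with TEMPO and PhI(OAc)2 in aqueous acetonitrile then leads to 6.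

3. Step 9. The process at risk is beta-hydride elimination of the palladium alkoxide (loss of bromine from the ring, oxidation of the alcohol), or base-induced silyl migration from 2'-O to the primary alkoxide, in competition with C–O reductive elimination. The fallback sets out from 16 and comes back at 17. It makes the ring-A phenol first and closes the ring by substitution at C2. Miyaura borylation (B2pin2, PdCl2(dppf), KOAc, dioxane, 80 °C) should give (2R)-2-[4-(3-methylbut-2-enyloxy)-2-(triisopropylsilyloxy)phenyl]-3-[4-(3-methylbut-2-enyloxy)-2-(4,4,5,5-tetramethyl-1,3,2-dioxaborolan-2-yl)phenyl]propan-1-ol F6. Oxidation (NaBO3·4H2O, THF/H2O, rt) should give (2R)-3-[2-hydroxy-4-(3-methylbut-2-enyloxy)phenyl]-2-[4-(3-methylbut-2-enyloxy)-2-(triisopropylsilyloxy)phenyl]propan-1-ol F7. A Mitsunobu reaction (PPh3, DIAD, THF, 0 °C), in which only the ring-A phenol is free, should then close the six-membered ring to 17.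

**Further compounds**

F1 | step 10 | (3R)-3-[4-acetoxy-5-(2-methylbut-3-en-2-yl)-2-(triisopropylsilyloxy)phenyl]-6-(2-methylbut-3-en-2-yl)chroman-7-yl acetate | C=CC(C)(C)c1cc2c(cc1OC(C)=O)OC[C@@H](c1cc(C(C)(C)C=C)c(OC(C)=O)cc1O[Si](C(C)C)(C(C)C)C(C)C)C2
F2 | step 1 | 2-hydroxy-4-(3-methylbut-2-enyloxy)benzaldehyde | O=Cc1ccc(OCC=C(C)C)cc1O
F3 | step 1 | 4-(3-methylbut-2-enyloxy)-2-(triisopropylsilyloxy)benzaldehyde | O=Cc1ccc(OCC=C(C)C)cc1O[Si](C(C)C)(C(C)C)C(C)C
F4 | step 1 | 1-ethenyl-4-(3-methylbut-2-enyloxy)-2-(triisopropylsilyloxy)benzene | C=Cc1ccc(OCC=C(C)C)cc1O[Si](C(C)C)(C(C)C)C(C)C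
F5 | step 1 | 2-[4-(3-methylbut-2-enyloxy)-2-(triisopropylsilyloxy)phenyl]ethanol | OCCc1ccc(OCC=C(C)C)cc1O[Si](C(C)C)(C(C)C)C(C)C
F6 | step 9 | (2R)-2-[4-(3-methylbut-2-enyloxy)-2-(triisopropylsilyloxy)phenyl]-3-[4-(3-methylbut-2-enyloxy)-2-(4,4,5,5-tetramethyl-1,3,2-dioxaborolan-2-yl)phenyl]propan-1-ol | OC[C@@H](c1ccc(OCC=C(C)C)cc1O[Si](C(C)C)(C(C)C)C(C)C)Cc1ccc(OCC=C(C)C)cc1B1OC(C)(C)C(C)(C)O1
F7 | step 9 | (2R)-3-[2-hydroxy-4-(3-methylbut-2-enyloxy)phenyl]-2-[4-(3-methylbut-2-enyloxy)-2-(triisopropylsilyloxy)phenyl]propan-1-ol | OC[C@@H](c1ccc(OCC=C(C)C)cc1O[Si](C(C)C)(C(C)C)C(C)C)Cc1ccc(OCC=C(C)C)cc1O
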